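**Retrosynthetic overview**
1. Feature: in the 6H-isochromen-6-one core (O2, C1, C3, C4, C4a, C5–C8, C8a) the pyran ring contains the enol ether O2–C1=C8a. Its β-carbon C8a is nucleophilic and the adjacent C8 is a carbinol beside the quaternary C7, so the C8–C8a bond is cut back to a C8 aldehyde and a C8a–H pyran.
2. The resulting 4-(acylmethylene)-4H-pyran is cut at C5–C6 into a 4-methylene-4H-pyran (γ-pyranone plus MeLi, dehydrated without acid) and an α-silyloxy acyl chloride.
3. C7 and the side-chain carbinol have the same substitution pattern and the same S sense, so both come from methyl (S)-2-methyloxirane-2-carboxylate through one bis(silyl ether).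
4. Side chain: E-selective Wittig enal synthesis, anti-selective crotylboration (sets both oxolane centres), hydroboration and ether closure. The pyranone follows by C-acylation of 4-methoxybut-3-en-2-one and cyclisation.
5. Order of ring formation: oxolane (step 7), pyran (step 10), carbocycle (step 16).

Key step: step 16

Assumption: the push–pull C4a=C5 bond of 22–24 rotates easily, so these compounds are drawn as the E isomer (acyl group on the C8a side), which is the one that can cyclise. Isochromenone numbering is used for the core throughout.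

**Step 1**
Reactants: 1 methyl (S)-2-methyloxirane-2-carboxylate
Product: 2 methyl (S)-2,3-dihydroxy-2-methylpropanoate
Conditions: H2SO4 (cat.), THF/H2O, rt
Reagents that add atoms: water, O
Why: Acid-catalysed epoxide hydrolysis in which water attacks the unsubstituted CH2 in an SN2 manner, because positive charge at C2 is disfavoured by the ester, so the C2–O bond is never broken and the S configuration is kept.

**Step 2**
Reactants: 2 methyl (S)-2,3-dihydroxy-2-methylpropanoate
Product: 3 methyl (S)-2-methyl-2,3-bis(triethylsilyloxy)propanoate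
Conditions: Et3SiOTf (2.4 equiv), 2,6-lutidine, CH2Cl2, −78 → 0 °C
Reagents that add atoms: triethylsilyl trifluoromethanesulfonate, CC[Si](CC)(CC)OS(=O)(=O)C(F)(F)F
Why: Silyl ether formation with a silyl triflate and a hindered pyridine base is strong enough to cover the tertiary α-hydroxy ester oxygen as well as the primary one, and no stereocentre is touched.

**Step 3**
Reactants: 3 methyl (S)-2-methyl-2,3-bis(triethylsilyloxy)propanoate
Product: 4 methyl (S)-2-methyl-3-oxo-2-(triethylsilyloxy)propanoate
Conditions: (COCl)2, DMSO, CH2Cl2, −78 → −40 °C; Et3N, −78 °C → rt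
Reagents that add atoms: none
Why: Swern conditions are known to cleave and oxidise primary triethylsilyl ethers directly (the chlorosulfonium ion attacks the accessible ether oxygen, Et3SiCl leaves, then the usual ylide collapse follows), whereas the tertiary silyl ether is too hindered to react and the product has no α-hydrogen to epimerise.

**Step 4**
Reactants: 4 methyl (S)-2-methyl-3-oxo-2-(triethylsilyloxy)propanoate; 5 2-(triphenylphosphoranylidene)propanal
Product: 6 methyl (2S,3E)-2,4-dimethyl-5-oxo-2-(triethylsilyloxy)pent-3-enoate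
Conditions: PhMe, 90 °C
Reagents that add atoms: none
Why: Wittig olefination with a stabilised α-methyl ylide should give the E trisubstituted enal (formyl group trans to the quaternary carbon), and the activated, non-enolisable aldehyde 4 should outcompete the product enal for the ylide.

**Step 5**
Reactants: 6 methyl (2S,3E)-2,4-dimethyl-5-oxo-2-(triethylsilyloxy)pent-3-enoate; 7 (E)-but-2-ene
Product: 9 methyl (2S,3E,5S,6S)-5-hydroxy-2,4,6-trimethyl-2-(triethylsilyloxy)octa-3,7-dienoate, via (E)-crotyldiisopinocampheylborane 8 (not isolated)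
Conditions: 7, KOt-Bu, n-BuLi, THF, −78 → −45 °C; (−)-Ipc2BOMe, −78 °C; BF3·OEt2; 6, −78 °C; NaOH, H2O2, 0 °C → rt
Reagents that add atoms: none
Why: Brown crotylboration through a closed Zimmerman–Traxler chair, in which the E-crotyl geometry gives the anti C5–OH/C6–CH3 relation and the isopinocampheyl groups derived from (+)-α-pinene direct attack to the Si face of the enal, sets 5S,6S under reagent control while the ester stays inert.

**Step 6**
Reactants: 9 methyl (2S,3E,5S,6S)-5-hydroxy-2,4,6-trimethyl-2-(triethylsilyloxy)octa-3,7-dienoate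
Product: 10 methyl (2S,3E,5S,6S)-5,8-dihydroxy-2,4,6-trimethyl-2-(triethylsilyloxy)oct-3-enoate
Conditions: 9-BBN (2.5 equiv), THF, 0 °C → rt; NaOH, H2O2, 0 °C
Reagents that add atoms: hydrogen peroxide, OO
Why: Hydroboration–oxidation with the bulky 9-BBN should add anti-Markovnikov to the monosubstituted alkene only, since the flanked trisubstituted alkene and the ester do not react with this borane.

**Step 7**
Reactants: 10 methyl (2S,3E,5S,6S)-5,8-dihydroxy-2,4,6-trimethyl-2-(triethylsilyloxy)oct-3-enoate
Product: 12 methyl (2S,3E)-2-methyl-4-[(2S,3S)-3-methyloxolan-2-yl]-2-(triethylsilyloxy)pent-3-enoate, via primary tosylate 11 (not isolated)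
Conditions: TsCl (1.05 equiv), Et3N, DMAP (cat.), CH2Cl2, 0 → 40 °C
Reagents that add atoms: none
Why: Selective sulfonylation of the primary alcohol followed by 5-exo-tet Williamson-type displacement by the C5 hydroxyl breaks no bond at a stereocentre, so the anti diol maps onto the trans-2,3-disubstituted (2S,3S)-oxolane, and the E alkene rules out lactonisation onto the ester.

**Step 8**
Reactants: 12 methyl (2S,3E)-2-methyl-4-[(2S,3S)-3-methyloxolan-2-yl]-2-(triethylsilyloxy)pent-3-enoate
Product: 13 potassium (2S,3E)-2-methyl-4-[(2S,3S)-3-methyloxolan-2-yl]-2-(triethylsilyloxy)pent-3-enoate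
Conditions: KOSiMe3, THF, rt → 40 °C; evaporation
Reagents that add atoms: potassium trimethylsilanolate, C[Si](C)(C)[O-].[K+]
Why: Anhydrous methyl ester cleavage with potassium trimethylsilanolate delivers the dry carboxylate salt without aqueous acid or base, and the quaternary α-carbon can neither epimerise nor let the alkene move into conjugation.

**Step 9**
Reactants: 13 potassium (2S,3E)-2-methyl-4-[(2S,3S)-3-methyloxolan-2-yl]-2-(triethylsilyloxy)pent-3-enoate; 14 (E)-4-methoxybut-3-en-2-one
Product: 16 (1E,6S,7E)-1-methoxy-6-methyl-8-[(2S,3S)-3-methyloxolan-2-yl]-6-(triethylsilyloxy)nona-1,7-diene-3,5-dione, via acyl chloride 15 (not isolated)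
Conditions: 13, (COCl)2, CH2Cl2, 0 °C, volatiles removed; added to 14 (2.1 equiv), LiN(SiMe3)2 (2.1 equiv), THF, −78 °C; AcOH
Reagents that add atoms: none
Why: A carboxylate salt and oxalyl chloride give the acyl chloride without releasing HCl, and Claisen-type C-acylation of the kinetic methyl-side lithium enolate of 14 should give the 1,3-diketone, the second equivalent of enolate taking up its acidic proton.

**Step 10**
Reactants: 16 (1E,6S,7E)-1-methoxy-6-methyl-8-[(2S,3S)-3-methyloxolan-2-yl]-6-(triethylsilyloxy)nona-1,7-diene-3,5-dione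
Product: 17 2-{(2S,3E)-4-[(2S,3S)-3-methyloxolan-2-yl]-2-(triethylsilyloxy)pent-3-en-2-yl}-4H-pyran-4-one
Conditions: CF3CO2H (cat.), PhMe, rt
Reagents that add atoms: none
Why: Acid-catalysed oxa-Michael addition of the enol oxygen to the β-methoxy enone and loss of methanol is an established γ-pyranone ring closure, and the tertiary silyl ether should survive because the electron-poor carbon beside it disfavours ionisation.

**Step 11**
Reactants: 3 methyl (S)-2-methyl-2,3-bis(triethylsilyloxy)propanoate
Product: 18 potassium (S)-2-methyl-2,3-bis(triethylsilyloxy)propanoate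
Conditions: KOSiMe3, THF, rt; evaporation
Reagents that add atoms: potassium trimethylsilanolate, C[Si](C)(C)[O-].[K+]
Why: The same anhydrous silanolate ester cleavage avoids the aqueous acid or base that would endanger the primary silyl ether, and the quaternary centre cannot epimerise.

**Step 12**
Reactants: 18 potassium (S)-2-methyl-2,3-bis(triethylsilyloxy)propanoate
Product: 19 (S)-2-methyl-2,3-bis(triethylsilyloxy)propanoyl chloride
Conditions: (COCl)2, CH2Cl2/hexane, 0 °C → rt; filtration, evaporation, used crude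
Reagents that add atoms: oxalyl chloride, O=C(Cl)C(=O)Cl
Why: Acyl chloride formation from a carboxylate salt and oxalyl chloride gives only KCl, CO and CO2 beside the product, so both silyl ethers stay in place, and the product cannot form a ketene since it has no α-hydrogen.

**Step 13**
Reactants: 17 2-{(2S,3E)-4-[(2S,3S)-3-methyloxolan-2-yl]-2-(triethylsilyloxy)pent-3-en-2-yl}-4H-pyran-4-one; 19 (S)-2-methyl-2,3-bis(triethylsilyloxy)propanoyl chloride
Product: 22 (3S)-3-methyl-1-[(4E)-2-{(2S,3E)-4-[(2S,3S)-3-methyloxolan-2-yl]-2-(triethylsilyloxy)pent-3-en-2-yl}-4H-pyran-4-ylidene]-3,4-bis(triethylsilyloxy)butan-2-one, via lithium pyranolate 20 (not isolated), via 4-methylenepyran 21 (not isolated)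
Conditions: 17, MeLi (1.0 equiv), THF, −78 °C; MsCl (1.0 equiv), −78 → −40 °C; 19 (1.3 equiv); i-Pr2NEt (slow addition), −40 → 0 °C
Reagents that add atoms: methyllithium, [Li]C
Why: 1,2-Addition of an organolithium to a γ-pyranone carbonyl is the classical entry to 4-alkylpyrylium salts, here reached without acid or water by ionisation of the mesylate; deprotonation gives the anhydrobase, whose exocyclic carbon is acylated by acyl chlorides because that attack regenerates an aromatic pyrylium ion, which a second deprotonation turns into the stable push–pull ketone.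

**Step 14**
Reactants: 22 the tris(triethylsilyl ether) ketone of step 13
Product: 23 (3S)-4-hydroxy-3-methyl-1-[(4E)-2-{(2S,3E)-4-[(2S,3S)-3-methyloxolan-2-yl]-2-(triethylsilyloxy)pent-3-en-2-yl}-4H-pyran-4-ylidene]-3-(triethylsilyloxy)butan-2-one
Conditions: PPTS (cat.), MeOH/CH2Cl2, 0 °C
Reagents that add atoms: none
Why: Mild acid-catalysed methanolysis distinguishes silyl ethers by steric access, so the primary triethylsilyl ether should go well before the two tertiary ones, and the absence of base avoids silyl migration from O7 to O8.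

**Step 15**
Reactants: 23 the primary alcohol of step 14
Product: 24 (2S)-2-methyl-4-[(4E)-2-{(2S,3E)-4-[(2S,3S)-3-methyloxolan-2-yl]-2-(triethylsilyloxy)pent-3-en-2-yl}-4H-pyran-4-ylidene]-3-oxo-2-(triethylsilyloxy)butanal
Conditions: Dess–Martin periodinane, NaHCO3, CH2Cl2, 0 °C → rt; filtered and used without chromatography
Reagents that add atoms: none
Why: Dess–Martin oxidation works under buffered, nucleophile-free conditions, which protects the non-enolisable β-keto aldehyde from deformylation and leaves the enol ethers, the alkene and the silyl ethers alone.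

**Step 16**
Reactants: 24 the β-keto aldehyde of step 15
Product: 25 (7S,8R)-8-hydroxy-7-methyl-3-{(2S,3E)-4-[(2S,3S)-3-methyloxolan-2-yl]-2-(triethylsilyloxy)pent-3-en-2-yl}-7-(triethylsilyloxy)-7,8-dihydro-6H-isochromen-6-one
Conditions: BF3·OEt2 (1.1 equiv), 2,6-di-tert-butyl-4-methylpyridine, CH2Cl2 (high dilution), −78 → −40 °C; aq. NaHCO3
Reagents that add atoms: none
Why: Proposed new method: BF3 on the aldehyde oxygen raises the electrophilicity of C8, the ring oxygen O2 pushes electron density through C1=C8a so that C8a adds to C8, and the C1 oxocarbenium ion that results gives up the C8a proton to the hindered pyridine, which restores the C1=C8a enol ether and the full pyranylidene ketone chromophore. The closest known reaction type is the intramolecular Prins or Mukaiyama-type addition of an enol ether β-carbon to a Lewis acid-activated aldehyde, which has not been shown with a 4-acylmethylene-4H-pyran as the nucleophile. The carbocycle closes in a 6-(enolexo)-exo-trig mode, with the C8=O bond and the C1=C8a bond both lying outside the ring that forms. C8 is set by the neighbouring C7 centre: in the half-chair transition state the C8–O(BF3) bond should stand pseudo-axial to avoid allylic 1,3-strain against C1–H and antiperiplanar to the axial, non-chelating C7–OSiEt3 bond (dipoles opposed, methyl equatorial), which leads to the 7,8-anti, 8R carbinol. The step needs C8a to react rather than C4 or C5: the push–pull C4a=C5 bond rotates easily so both geometric isomers are available, closure at C4 is held back by the fully substituted carbon on C3, and closure at C5 would give a strained four-membered ring. BF3 also binds the more basic C6 ketone and so silences part of the nucleophile, but it exchanges fast between the two carbonyl groups and only the aldehyde-bound form is consumed.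

**Step 17**
Reactants: 25 the bis(triethylsilyl ether) of step 16
Product: 26 (7S,8R)-7,8-dihydroxy-3-{(2S,3E)-2-hydroxy-4-[(2S,3S)-3-methyloxolan-2-yl]pent-3-en-2-yl}-7-methyl-7,8-dihydro-6H-isochromen-6-one (CNP0502247.2)
Conditions: HF·pyridine, pyridine, THF, 0 °C → rt (plastic vessel)
Reagents that add atoms: none
Why: Fluoride-driven Si–O cleavage in a pyridine-buffered medium should remove both tertiary silyl ethers without ionising the tertiary allylic or the C8 carbinol and without exposing the base- and amine-sensitive pyran ring to a nucleophile.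

**Compound list**
1 | methyl (S)-2-methyloxirane-2-carboxylate | COC(=O)[C@]1(C)CO1 | starting material
2 | methyl (S)-2,3-dihydroxy-2-methylpropanoate | COC(=O)[C@@](C)(O)CO | intermediate
3 | methyl (S)-2-methyl-2,3-bis(triethylsilyloxy)propanoate | COC(=O)[C@@](C)(O[Si](CC)(CC)CC)CO[Si](CC)(CC)CC | intermediate
4 | methyl (S)-2-methyl-3-oxo-2-(triethylsilyloxy)propanoate | COC(=O)[C@@](C)(O[Si](CC)(CC)CC)C=O | intermediate
5 | 2-(triphenylphosphoranylidene)propanal | CC(C=O)=P(c1ccccc1)(c1ccccc1)c1ccccc1 | starting material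
6 | methyl (2S,3E)-2,4-dimethyl-5-oxo-2-(triethylsilyloxy)pent-3-enoate | C/C(=C\[C@](C)(O[Si](CC)(CC)CC)C(=O)OC)C=O | intermediate
7 | (E)-but-2-ene | C/C=C/C | starting material
8 | (E)-crotyldiisopinocampheylborane (isopinocampheyl groups from (+)-α-pinene) | C/C=C/CB([C@@H]1C[C@@H]2C[C@H]([C@H]1C)C2(C)C)[C@@H]1C[C@@H]2C[C@H]([C@H]1C)C2(C)C | intermediate
9 | methyl (2S,3E,5S,6S)-5-hydroxy-2,4,6-trimethyl-2-(triethylsilyloxy)octa-3,7-dienoate | C/C(=C\[C@](C)(O[Si](CC)(CC)CC)C(=O)OC)[C@@H](O)[C@@H](C)C=C | intermediate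
10 | methyl (2S,3E,5S,6S)-5,8-dihydroxy-2,4,6-trimethyl-2-(triethylsilyloxy)oct-3-enoate | C/C(=C\[C@](C)(O[Si](CC)(CC)CC)C(=O)OC)[C@@H](O)[C@@H](C)CCO | intermediate
11 | methyl (2S,3E,5S,6S)-5-hydroxy-2,4,6-trimethyl-8-(4-toluenesulfonyloxy)-2-(triethylsilyloxy)oct-3-enoate | C/C(=C\[C@](C)(O[Si](CC)(CC)CC)C(=O)OC)[C@@H](O)[C@@H](C)CCOS(=O)(=O)c1ccc(C)cc1 | intermediate
12 | methyl (2S,3E)-2-methyl-4-[(2S,3S)-3-methyloxolan-2-yl]-2-(triethylsilyloxy)pent-3-enoate | C/C(=C\[C@](C)(O[Si](CC)(CC)CC)C(=O)OC)[C@H]1OCC[C@@H]1C | intermediate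
13 | potassium (2S,3E)-2-methyl-4-[(2S,3S)-3-methyloxolan-2-yl]-2-(triethylsilyloxy)pent-3-enoate | C/C(=C\[C@](C)(O[Si](CC)(CC)CC)C(=O)[O-])[C@H]1OCC[C@@H]1C.[K+] | intermediate
14 | (E)-4-methoxybut-3-en-2-one | CO/C=C/C(C)=O | starting material
15 | (2S,3E)-2-methyl-4-[(2S,3S)-3-methyloxolan-2-yl]-2-(triethylsilyloxy)pent-3-enoyl chloride | C/C(=C\[C@](C)(O[Si](CC)(CC)CC)C(=O)Cl)[C@H]1OCC[C@@H]1C | intermediate
16 | (1E,6S,7E)-1-methoxy-6-methyl-8-[(2S,3S)-3-methyloxolan-2-yl]-6-(triethylsilyloxy)nona-1,7-diene-3,5-dione | C/C(=C\[C@](C)(O[Si](CC)(CC)CC)C(=O)CC(=O)/C=C/OC)[C@H]1OCC[C@@H]1C | intermediate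
17 | 2-{(2S,3E)-4-[(2S,3S)-3-methyloxolan-2-yl]-2-(triethylsilyloxy)pent-3-en-2-yl}-4H-pyran-4-one | C/C(=C\[C@](C)(O[Si](CC)(CC)CC)C1=CC(=O)C=CO1)[C@H]1OCC[C@@H]1C | intermediate
18 | potassium (S)-2-methyl-2,3-bis(triethylsilyloxy)propanoate | [K+].[O-]C(=O)[C@@](C)(O[Si](CC)(CC)CC)CO[Si](CC)(CC)CC | intermediate
19 | (S)-2-methyl-2,3-bis(triethylsilyloxy)propanoyl chloride | ClC(=O)[C@@](C)(O[Si](CC)(CC)CC)CO[Si](CC)(CC)CC | intermediate
20 | lithium 4-methyl-2-{side chain of 17}-4H-pyran-4-olate (both C4 epimers) | C/C(=C\[C@](C)(O[Si](CC)(CC)CC)C1=CC(C)([O-])C=CO1)[C@H]1OCC[C@@H]1C.[Li+] | intermediate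
21 | 4-methylene-2-{(2S,3E)-4-[(2S,3S)-3-methyloxolan-2-yl]-2-(triethylsilyloxy)pent-3-en-2-yl}-4H-pyran | C/C(=C\[C@](C)(O[Si](CC)(CC)CC)C1=CC(=C)C=CO1)[C@H]1OCC[C@@H]1C | intermediate
22 | (3S)-3-methyl-1-[(4E)-2-{side chain of 17}-4H-pyran-4-ylidene]-3,4-bis(triethylsilyloxy)butan-2-one | C/C(=C\[C@](C)(O[Si](CC)(CC)CC)C1=C/C(=C/C(=O)[C@@](C)(O[Si](CC)(CC)CC)CO[Si](CC)(CC)CC)C=CO1)[C@H]1OCC[C@@H]1C | intermediate
23 | (3S)-4-hydroxy-3-methyl-1-[(4E)-2-{side chain of 17}-4H-pyran-4-ylidene]-3-(triethylsilyloxy)butan-2-one | C/C(=C\[C@](C)(O[Si](CC)(CC)CC)C1=C/C(=C/C(=O)[C@@](C)(O[Si](CC)(CC)CC)CO)C=CO1)[C@H]1OCC[C@@H]1C | intermediate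
24 | (2S)-2-methyl-3-oxo-4-[(4E)-2-{side chain of 17}-4H-pyran-4-ylidene]-2-(triethylsilyloxy)butanal | C/C(=C\[C@](C)(O[Si](CC)(CC)CC)C1=C/C(=C/C(=O)[C@@](C)(O[Si](CC)(CC)CC)C=O)C=CO1)[C@H]1OCC[C@@H]1C | intermediate
25 | (7S,8R)-8-hydroxy-7-methyl-3-{side chain of 17}-7-(triethylsilyloxy)-7,8-dihydro-6H-isochromen-6-one | C/C(=C\[C@](C)(O[Si](CC)(CC)CC)C1=CC2=CC(=O)[C@@](C)(O[Si](CC)(CC)CC)[C@H](O)C2=CO1)[C@H]1OCC[C@@H]1C | intermediate
26 | (7S,8R)-7,8-dihydroxy-3-{(2S,3E)-2-hydroxy-4-[(2S,3S)-3-methyloxolan-2-yl]pent-3-en-2-yl}-7-methyl-7,8-dihydro-6H-isochromen-6-one | C/C(=C\[C@](C)(O)C1=CC2=CC(=O)[C@@](C)(O)[C@H](O)C2=CO1)[C@H]1OCC[C@@H]1C | target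

**Step count**
Total step count: 17.
Longest linear sequence: 15 steps (steps 1–10 and 13–17). Steps 11 and 12 branch off from 3.

**Steps most likely to fail**

Step 16 (key step).
- What may go wrong: the Lewis acid may rest on the C6 ketone, so that the pyran ring is too electron-poor to attack. It may also trigger ionisation of the tertiary allylic silyl ether, a 1,2-acyl shift of the α-silyloxy aldehyde, closure at C4, or poor facial selectivity at C8.
- Fallback: the C–H hydroxyalkylation is replaced by a Nozaki–Hiyama–Kishi closure of the same C8–C8a bond from a C8a iodide. It sets out from pyranone 17.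
- Iodine with pyridine in CH2Cl2 is an α-iodination of a β-unsubstituted enone by addition–elimination. It is open only to the C5=C6 bond of the pyranone because C2 is blocked, and it should give the 5-iodopyranone F1.
- MeMgBr in place of MeLi (to avoid halogen–metal exchange), then MsCl, 19 and i-Pr2NEt in the manner of step 13, should give the iodinated pyranylidene ketone F2.
- PPTS in MeOH should give the iodinated primary alcohol F3, and Dess–Martin periodinane the iodo aldehyde F4.
- CrCl2 with catalytic NiCl2 in DMF should then add the C8a alkenylchromium species to the aldehyde. The regiochemistry is fixed by the position of the iodine, and the fallback comes back to the route at 25.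

Step 13.
- What may go wrong: MeLi may attack the unsubstituted C6 of the pyranone in a conjugate manner with ring opening. The methylenepyran may oligomerise before it is acylated, or acylation by the hindered acyl chloride may be too slow.
- Fallback: the methylenepyran is avoided and the C4a=C5 bond is made by the known condensation of a 4-alkoxypyrylium salt with an active methylene compound. It sets out from 19 and 17.
- The lithium enolate of allyl acetate (LiN(i-Pr)2, THF, −78 °C, two equivalents) should be acylated by 19 to the allyl β-keto ester F5.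
- MeOTf in CH2Cl2 should O-methylate 17 to the 4-methoxypyrylium triflate F6.
- F5, F6 and i-Pr2NEt should give, by addition at C4 and loss of methanol, the pyranylidene β-keto ester F7.
- Pd(PPh3)4 with HCO2H/Et3N (palladium-catalysed deallylation and decarboxylation) should then remove the ester group, and the fallback comes back to the route at 22.

Step 9.
- What may go wrong: the enolate may be acylated on oxygen, the reaction of the hindered acyl chloride may be slow, or the tertiary allylic acyl chloride may lose carbon monoxide.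
- Fallback: acyl substitution is replaced by aldol addition and oxidation. It sets out from ester 12 and skips step 8.
- i-Bu2AlH in CH2Cl2 at −78 °C should stop at the α-silyloxy aldehyde F8.
- The lithium enolate of 14 should add to it to give the β-hydroxy ketone F9 as a mixture of carbinol epimers, which is of no consequence.
- Dess–Martin periodinane should oxidise F9 to the diketone, and the fallback comes back to the route at 16.

**Further compounds**
F1 | step 16 | 5-iodo-2-{(2S,3E)-4-[(2S,3S)-3-methyloxolan-2-yl]-2-(triethylsilyloxy)pent-3-en-2-yl}-4H-pyran-4-one | C/C(=C\[C@](C)(O[Si](CC)(CC)CC)C1=CC(=O)C(I)=CO1)[C@H]1OCC[C@@H]1C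
F2 | step 16 | C8a-iodo analogue of 22 | C/C(=C\[C@](C)(O[Si](CC)(CC)CC)C1=C/C(=C/C(=O)[C@@](C)(O[Si](CC)(CC)CC)CO[Si](CC)(CC)CC)C(I)=CO1)[C@H]1OCC[C@@H]1C
F3 | step 16 | C8a-iodo analogue of 23 | C/C(=C\[C@](C)(O[Si](CC)(CC)CC)C1=C/C(=C/C(=O)[C@@](C)(O[Si](CC)(CC)CC)CO)C(I)=CO1)[C@H]1OCC[C@@H]1C
F4 | step 16 | C8a-iodo analogue of 24 | C/C(=C\[C@](C)(O[Si](CC)(CC)CC)C1=C/C(=C/C(=O)[C@@](C)(O[Si](CC)(CC)CC)C=O)C(I)=CO1)[C@H]1OCC[C@@H]1C
F5 | step 13 | allyl (4S)-4-methyl-3-oxo-4,5-bis(triethylsilyloxy)pentanoate | C=CCOC(=O)CC(=O)[C@@](C)(O[Si](CC)(CC)CC)CO[Si](CC)(CC)CC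
F6 | step 13 | 4-methoxy-2-{(2S,3E)-4-[(2S,3S)-3-methyloxolan-2-yl]-2-(triethylsilyloxy)pent-3-en-2-yl}pyrylium trifluoromethanesulfonate | C/C(=C\[C@](C)(O[Si](CC)(CC)CC)c1cc(OC)cc[o+]1)[C@H]1OCC[C@@H]1C.[O-]S(=O)(=O)C(F)(F)F
F7 | step 13 | allyl (4S)-4-methyl-3-oxo-2-[2-{side chain of 17}-4H-pyran-4-ylidene]-4,5-bis(triethylsilyloxy)pentanoate | C/C(=C\[C@](C)(O[Si](CC)(CC)CC)C1=CC(=C(C(=O)OCC=C)C(=O)[C@@](C)(O[Si](CC)(CC)CC)CO[Si](CC)(CC)CC)C=CO1)[C@H]1OCC[C@@H]1C
F8 | step 9 | (2S,3E)-2-methyl-4-[(2S,3S)-3-methyloxolan-2-yl]-2-(triethylsilyloxy)pent-3-enal | C/C(=C\[C@](C)(O[Si](CC)(CC)CC)C=O)[C@H]1OCC[C@@H]1C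
F9 | step 9 | (1E,6S,7E)-5-hydroxy-1-methoxy-6-methyl-8-[(2S,3S)-3-methyloxolan-2-yl]-6-(triethylsilyloxy)nona-1,7-dien-3-one (both C5 epimers) | C/C(=C\[C@](C)(O[Si](CC)(CC)CC)C(O)CC(=O)/C=C/OC)[C@H]1OCC[C@@H]1C
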